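**Plan**

- Cuts: the hydroquinone and the ring-B enedione are unmasked last (aryl methyl ethers, C1 ketal, C4 silyl ether); the ring-A C(Me)=CH unit goes back to a C6 ketone; then the C4a–aryl bond, the C8–aryl bond, ring A (Robinson annulation) and the C8a–prenyl bond are cut.
- Forward: ring B is the starting cyclohexanedione; prenylation and Robinson annulation add ring A; the arene is attached at C8 by conjugate addition; closure of the five-membered ring C8–aryl–aryl–C4a–C8a completes the benzo-fused bicyclo[3.2.1]octane.
- Enabling feature: C4a, the aryl-bearing quaternary carbon, is the fully substituted β-carbon of the ring-A enone (C6=O, C5=C4a). It stands 1,3 to the benzylic CH C8 across the prenyl-bearing quaternary C8a, so an ortho-palladated aryl on C8 reaches C4a through a five-membered ring.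
- Stereochemistry: C8a from the L-proline-derived catalyst of the aldol cyclisation; C8 from addition anti to prenyl; C4a from the tether, the arene being held on the face opposite to prenyl.
- Numbering: decalin (Wieland–Miescher) numbering is used throughout, also for the cage compounds: C1 ketal/ketone, C4 oxygenated ring-B carbon, C4a and C8a ring-fusion carbons, C6 ring-A ketone, C8 aryl-bearing CH.

Key step: step 9

Assumption: the γ-hydroxylation of step 5 is drawn as the pseudoaxial alcohol cis to prenyl, the usual result of peracid attack on dienol ethers of angularly substituted octalones. C4 ends as a ketone, so the other epimer would serve equally.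

**Route**

Step 1
Reactants: 1 cyclohexane-1,3-dione; 2 prenyl bromide
Product: 3 2-(3-methylbut-2-enyl)cyclohexane-1,3-dione
Conditions: NaOH (1 equiv), H2O, 0 °C to rt
Reagents that add atoms: none
Why: C-alkylation of the 1,3-dione enolate by the allylic bromide (SN2) should prevail in water, where hydrogen bonding to the enolate oxygens disfavours O-alkylation.

Step 2
Reactants: 3 2-(3-methylbut-2-enyl)cyclohexane-1,3-dione; 4 methyl vinyl ketone
Product: 5 2-(3-methylbut-2-enyl)-2-(3-oxobutyl)cyclohexane-1,3-dione
Conditions: Et3N (0.1 equiv), EtOAc, rt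
Reagents that add atoms: none
Why: Amine-catalysed Michael addition of the acidic 2-substituted 1,3-dione to the enone creates the quaternary carbon that becomes C8a and is the first half of a Robinson annulation.

Step 3
Reactants: 5 2-(3-methylbut-2-enyl)-2-(3-oxobutyl)cyclohexane-1,3-dione
Product: 7 (R)-8a-(3-methylbut-2-enyl)-3,4,8,8a-tetrahydronaphthalene-1,6(2H,7H)-dione, via cis-fused bicyclic ketol 6 (not isolated)
Conditions: N-tosyl-(Sa)-binam-L-prolinamide (2 mol%), PhCO2H (1 mol%), neat, rt
Reagents that add atoms: none
Why: Enamine-mediated intramolecular aldol cyclisation and dehydration (Hajos–Parrish–Eder–Sauer–Wiechert reaction, second half of the Robinson annulation) closes ring A, and the L-proline-derived catalyst selects one of the two enantiotopic ring carbonyls, which sets C8a in the same spatial sense as in the (S)-methyl series (descriptor R here because prenyl outranks C8).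

Step 4
Reactants: 7 (R)-8a-(3-methylbut-2-enyl)-3,4,8,8a-tetrahydronaphthalene-1,6(2H,7H)-dione
Product: 8 C1 ethylene ketal of enedione 7
Conditions: ethylene glycol, p-TsOH·H2O (cat), 4 Å MS, rt
Reagents that add atoms: ethylene glycol, OCCO
Why: Acid-catalysed ketalisation is selective for the saturated C1 ketone because the conjugated C6 carbonyl is much less electrophilic, as is usual for Wieland–Miescher-type diones.

Step 5
Reactants: 8 C1 ethylene ketal of enedione 7
Product: 10 4-hydroxy enone ketal (OH cis to prenyl), via extended trimethylsilyl dienol ether 9 (not isolated)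
Conditions: TMSOTf, Et3N, CH2Cl2, 0 °C; then mCPBA (1 equiv), NaHCO3, CH2Cl2, −30 °C; aqueous work-up
Reagents that add atoms: mCPBA, OOC(=O)c1cccc(Cl)c1
Why: Soft enolisation gives the extended silyl dienol ether, which the peracid epoxidises at the electron-rich C4=C4a terminus before the isolated prenyl alkene (one equivalent, low temperature), and opening of the epoxide with loss of silyl gives the γ-hydroxy enone (vinylogous Rubottom oxidation), attack at C4 being pseudoaxial on the prenyl face as with steroidal dienol ethers.

Step 6
Reactants: 10 4-hydroxy enone ketal (OH cis to prenyl)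
Product: 11 4-triethylsilyloxy enone ketal
Conditions: TESOTf, 2,6-lutidine, CH2Cl2, −78 °C
Reagents that add atoms: triethylsilyl triflate, CC[Si](CC)(CC)OS(=O)(=O)C(F)(F)F
Why: Silyl triflate and a hindered pyridine base silylate the pseudoaxial secondary alcohol (standard silyl ether protection), triethylsilyl being chosen so that it leaves together with the ketal in step 12.

Step 7
Reactants: 11 4-triethylsilyloxy enone ketal
Product: 13 cross-conjugated 4a(5),7-dien-6-one, via cross-conjugated trimethylsilyl dienol ether 12 (not isolated)
Conditions: LDA, TMSCl, THF, −78 °C; then Pd(OAc)2 (1.1 equiv), MeCN, rt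
Reagents that add atoms: none
Why: Kinetic deprotonation of the enone at the α' carbon C7 with in situ O-silylation, then oxidation of the silyl enol ether by divalent palladium through an oxa-π-allyl complex and β-hydride loss from C8 (Saegusa–Ito oxidation), installs the C7=C8 bond.

Step 8
Reactants: 13 cross-conjugated 4a(5),7-dien-6-one; 14 2,3-dibromo-1,4-dimethoxybenzene
Product: 17 8-(2-bromo-3,6-dimethoxyphenyl) enone (aryl trans to prenyl), via (2-bromo-3,6-dimethoxyphenyl)magnesium chloride 15 (not isolated), via trimethylsilyl enol ether adduct 16 (not isolated)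
Conditions: 14, iPrMgCl·LiCl (1 equiv), THF, −20 °C; then CuBr·SMe2 (0.2 equiv), TMSCl, 13, THF, −40 to −20 °C; then 10% aq citric acid, 0 °C
Reagents that add atoms: none
Why: Bromine–magnesium exchange on one of the two equivalent bromides, then copper-catalysed and chlorosilane-accelerated 1,4-addition of the aryl Grignard to the less substituted terminus C8 of the cross-conjugated dienone on the face opposite to the pseudoaxial prenyl group (as in 1α-additions to steroidal 1,4-dien-3-ones), sets C8, and mild acid hydrolyses the silyl enol ether while the low temperature keeps the ortho-bromoaryl metal from collapsing to an aryne.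

Step 9
Reactants: 17 8-(2-bromo-3,6-dimethoxyphenyl) enone (aryl trans to prenyl)
Product: 18 arene-bridged cage ketone (4a,8-ortho-phenylene-bridged decalin-6-one)
Conditions: Pd(OAc)2 (10 mol%), PPh3 (25 mol%), HCO2Na (1.5 equiv), nBu4NCl (1 equiv), degassed DMF, 85 °C
Reagents that add atoms: none
Why: Zerovalent palladium formed in situ inserts into the aryl C–Br bond, the arylpalladium bromide adds across the C5=C4a enone with the aryl going to the β-carbon C4a, and the palladium enolate at C5, which has no β-hydrogen on the now quaternary C4a, is cleaved by formate (hydride transfer, loss of CO2, C–H reductive elimination) to the saturated ketone. This is an intramolecular reductive Heck reaction, a palladium-catalysed conjugate arylation that is an established way to benzylic quaternary carbons. The new five-membered ring (C8, two arene carbons, C4a, C8a) closes in the 5-exo-trig mode and completes the benzo-fused bicyclo[3.2.1]octane. The new stereocentre C4a is dictated by the tether: the aryl group is pseudoaxial on C8 on the face opposite to prenyl and can reach only that face of C4a. The step needs carbopalladation to outrun direct formate reduction of the arylpalladium and insertion into the prenyl alkene; the sparingly soluble formate keeps the hydride supply slow, the enone is the activated and nearest alkene, and the trisubstituted prenyl alkene lies trans-diaxial to the arene and out of reach.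

Step 10
Reactants: 18 arene-bridged cage ketone (4a,8-ortho-phenylene-bridged decalin-6-one)
Product: 20 C6 enol triflate (C6=C7), via C6–C7 lithium enolate 19 (not isolated)
Conditions: LDA, THF, −78 °C; then N-(5-chloro-2-pyridyl)triflimide (Comins' reagent), −78 to −40 °C
Reagents that add atoms: N-(5-chloro-2-pyridyl)triflimide, FC(F)(F)S(=O)(=O)N(c1ccc(Cl)cn1)S(=O)(=O)C(F)(F)F
Why: Kinetic deprotonation with the hindered amide base should take a proton from the C7 methylene, which is flanked by the tertiary C8, in preference to the C5 methylene, which is flanked by the quaternary C4a and its silyloxy-bearing neighbour, and O-triflation of the enolate (enol triflate formation) fixes the C6=C7 bond.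

Step 11
Reactants: 20 C6 enol triflate (C6=C7)
Product: 21 6-methyl-6,7-ene cage compound
Conditions: Fe(acac)3 (iron tris(acetylacetonate), 10 mol%), MeMgBr, THF/NMP, −30 to 0 °C
Reagents that add atoms: methylmagnesium bromide, C[Mg]Br
Why: Iron-catalysed cross-coupling of the alkenyl triflate with the methyl Grignard reagent (Kumada-type coupling) replaces the triflate by methyl at low temperature without touching the ketal, the silyl ether or the aryl ethers.

Step 12
Reactants: 21 6-methyl-6,7-ene cage compound
Product: 22 4-hydroxy-1-ketone
Conditions: 2 M aq HCl, THF, rt to 40 °C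
Reagents that add atoms: water, O
Why: Aqueous acid hydrolyses the dioxolane and the triethylsilyl ether in one operation (acetal hydrolysis and desilylation), and the two trisubstituted alkenes should tolerate the dilute acid at mild temperature.

Step 13
Reactants: 22 4-hydroxy-1-ketone
Product: 24 ring-B 2-ene-1,4-dione (hydroquinone dimethyl ether), via ring-B 1,4-diketone 23 (not isolated)
Conditions: IBX (4 equiv), DMSO, rt, then 70 °C
Reagents that add atoms: none
Why: IBX first oxidises the secondary alcohol to the ketone and then, on warming, dehydrogenates the 1,4-diketone through its enol across C2–C3 (IBX dehydrogenation of ketones), the only position available because C4a and C8a are quaternary, so that over-oxidation is excluded.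

Step 14
Reactants: 24 ring-B 2-ene-1,4-dione (hydroquinone dimethyl ether)
Product: 25 para-quinone
Conditions: (NH4)2Ce(NO3)6 (2.5 equiv), MeCN/H2O, 0 °C
Reagents that add atoms: water, O
Why: Single-electron oxidation of the electron-rich hydroquinone dimethyl ether by tetravalent cerium with water as the oxygen source (oxidative demethylation to the para-quinone) leaves the alkenes and the enedione untouched.

Step 15
Reactants: 25 para-quinone
Product: 26 target hydroquinone CNP0166383.1
Conditions: Na2S2O4 (1.2 equiv), EtOAc/H2O, 0 °C, argon
Reagents that add atoms: none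
Why: Dithionite reduces the benzoquinone to the hydroquinone within minutes in a two-phase system (quinone reduction), far faster than it attacks the less easily reduced ring-B enedione, and no stereocentre is affected.

**Compound list**

1 | cyclohexane-1,3-dione | O=C1CCCC(=O)C1 | starting material
2 | prenyl bromide (1-bromo-3-methylbut-2-ene) | CC(C)=CCBr | starting material
3 | 2-(3-methylbut-2-enyl)cyclohexane-1,3-dione | CC(C)=CCC1C(=O)CCCC1=O | intermediate
4 | methyl vinyl ketone (but-3-en-2-one) | CC(=O)C=C | starting material
5 | 2-(3-methylbut-2-enyl)-2-(3-oxobutyl)cyclohexane-1,3-dione | CC(C)=CCC1(CCC(C)=O)C(=O)CCCC1=O | intermediate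
6 | cis-fused bicyclic ketol, 4a-hydroxy-8a-prenyl-octahydronaphthalene-1,6-dione with OH cis to prenyl (formed in situ) | CC(C)=CC[C@]12CCC(=O)C[C@@]1(O)CCCC2=O | intermediate
7 | (R)-8a-(3-methylbut-2-enyl)-3,4,8,8a-tetrahydronaphthalene-1,6(2H,7H)-dione | CC(C)=CC[C@]12CCC(=O)C=C1CCCC2=O | intermediate
8 | C1 ethylene ketal of enedione 7 (8aR; C6 enone, C4a=C5) | CC(C)=CC[C@]12CCC(=O)C=C1CCCC23OCCO3 | intermediate
9 | extended trimethylsilyl dienol ether of 8 (C6–OTMS, C5=C6 and C4=C4a; formed in situ) | CC(C)=CC[C@]12CCC(O[Si](C)(C)C)=CC1=CCCC23OCCO3 | intermediate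
10 | 4-hydroxy enone ketal, OH on C4 cis to prenyl on C8a | CC(C)=CC[C@]12CCC(=O)C=C1[C@H](O)CCC23OCCO3 | intermediate
11 | 4-triethylsilyloxy enone ketal (OTES cis to prenyl) | CC(C)=CC[C@]12CCC(=O)C=C1[C@H](O[Si](CC)(CC)CC)CCC23OCCO3 | intermediate
12 | cross-conjugated trimethylsilyl dienol ether of 11 (C6–OTMS, C6=C7 and C4a=C5; formed in situ) | CC(C)=CC[C@]12CC=C(O[Si](C)(C)C)C=C1[C@H](O[Si](CC)(CC)CC)CCC23OCCO3 | intermediate
13 | cross-conjugated dienone (C6 ketone, C4a=C5 and C7=C8, C1 ketal, C4 OTES cis to prenyl) | CC(C)=CC[C@]12C=CC(=O)C=C1[C@H](O[Si](CC)(CC)CC)CCC23OCCO3 | intermediate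
14 | 2,3-dibromo-1,4-dimethoxybenzene | COc1ccc(OC)c(Br)c1Br | starting material
15 | (2-bromo-3,6-dimethoxyphenyl)magnesium chloride (formed in situ) | COc1ccc(OC)c(Br)c1[Mg]Cl | intermediate
16 | trimethylsilyl enol ether (C6=C7) of 17 (formed in situ) | CC(C)=CC[C@]12[C@@H](c3c(OC)ccc(OC)c3Br)C=C(O[Si](C)(C)C)C=C1[C@H](O[Si](CC)(CC)CC)CCC23OCCO3 | intermediate
17 | 8-(2-bromo-3,6-dimethoxyphenyl) enone: C6 ketone, C4a=C5, aryl on C8 trans to prenyl on C8a, C1 ketal, C4 OTES cis to prenyl | CC(C)=CC[C@]12[C@@H](c3c(OC)ccc(OC)c3Br)CC(=O)C=C1[C@H](O[Si](CC)(CC)CC)CCC23OCCO3 | intermediate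
18 | arene-bridged cage ketone: 3,6-dimethoxy-1,2-phenylene bridging C4a and C8, C6 ketone, C1 ketal, C4 OTES, prenyl on C8a over the three-carbon bridge | CC(C)=CC[C@@]12C3(OCCO3)CC[C@@H](O[Si](CC)(CC)CC)[C@@]14CC(=O)C[C@@H]2c1c(OC)ccc(OC)c14 | intermediate
19 | lithium enolate of 18 toward C7 (formed in situ) | CC(C)=CC[C@@]12C3(OCCO3)CC[C@@H](O[Si](CC)(CC)CC)[C@@]14CC([O-])=C[C@@H]2c1c(OC)ccc(OC)c14.[Li+] | intermediate
20 | C6 enol triflate of 18 with C6=C7 | CC(C)=CC[C@@]12C3(OCCO3)CC[C@@H](O[Si](CC)(CC)CC)[C@@]14CC(OS(=O)(=O)C(F)(F)F)=C[C@@H]2c1c(OC)ccc(OC)c14 | intermediate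
21 | 6-methyl-6,7-ene cage compound (C1 ketal, C4 OTES) | CC(C)=CC[C@@]12C3(OCCO3)CC[C@@H](O[Si](CC)(CC)CC)[C@@]14CC(C)=C[C@@H]2c1c(OC)ccc(OC)c14 | intermediate
22 | 4-hydroxy-1-ketone (ring B deprotected) | CC(C)=CC[C@@]12C(=O)CC[C@@H](O)[C@@]14CC(C)=C[C@@H]2c1c(OC)ccc(OC)c14 | intermediate
23 | ring-B 1,4-diketone (formed in situ) | CC(C)=CC[C@@]12C(=O)CCC(=O)[C@@]14CC(C)=C[C@@H]2c1c(OC)ccc(OC)c14 | intermediate
24 | ring-B 2-ene-1,4-dione, hydroquinone dimethyl ether | CC(C)=CC[C@@]12C(=O)C=CC(=O)[C@@]14CC(C)=C[C@@H]2c1c(OC)ccc(OC)c14 | intermediate
25 | para-quinone of the cage enedione | CC(C)=CC[C@@]12C(=O)C=CC(=O)[C@@]14CC(C)=C[C@@H]2C1=C4C(=O)C=CC1=O | intermediate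
26 | CNP0166383.1 (hydroquinone) | CC(C)=CC[C@@]12C(=O)C=CC(=O)[C@@]13CC(C)=C[C@@H]2c1c(O)ccc(O)c13 | target

**Count and risks**

Total step count: 15. Longest linear sequence: 15 steps (1 to 26); arene 14 enters directly in step 8.

Steps most likely to fail:

1. Step 8. The ortho-bromoaryl magnesium or copper species may eliminate to an aryne, or add too slowly to the neopentyl carbon C8, before productive 1,4-addition occurs. Fallback: replace the carbanion by an aryl-rhodium nucleophile. Grignard 15 is quenched with B(OMe)3 and hydrolysed to (2-bromo-3,6-dimethoxyphenyl)boronic acid F1. F1, used in excess, is added to dienone 13 with [Rh(OH)(cod)]2 (monovalent rhodium) in dioxane/H2O at 60–80 °C (Hayashi–Miyaura conjugate addition, which tolerates aryl bromides and heating). Protonation of the rhodium enolate should give enone 17 directly. The fallback sets out from 13 and 15 and returns to the route at 17.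

2. Step 9. Formate may reduce the arylpalladium before it inserts (hydrodebromination), or insertion into the trisubstituted enone next to the quaternary C8a may be too slow. Fallback: form the same C4a–aryl bond by radical chemistry. Slow addition of Bu3SnH and AIBN to 17 in benzene at 80 °C generates the aryl radical, which should cyclise 5-exo onto the β-carbon of the enone; the α-keto radical is then reduced by the stannane to 18. The fallback sets out from 17 and returns at 18 without a new compound.

3. Step 10. Enolisation may not discriminate well enough between the C7 and C5 methylenes, giving a mixture of regioisomeric triflates. Fallback: take regiocontrol from hydrazone geometry instead of kinetic basicity. Ketone 18 is condensed with 2,4,6-triisopropylbenzenesulfonyl hydrazide in THF/MeOH to the 2,4,6-triisopropylbenzenesulfonyl hydrazone F2, whose N–N bond should lie on the side of the less hindered C7. sec-BuLi or n-BuLi (2.2 equiv) in THF/TMEDA, −78 to 0 °C, removes the syn α-proton at C7 and, after loss of sulfinate and nitrogen, gives the C6 vinyllithium (Shapiro reaction). Quenching with MeI should give 21. The fallback sets out from 18 and returns at 21, bypassing 20.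

**Further compounds**

F1 | step 8 | (2-bromo-3,6-dimethoxyphenyl)boronic acid | COc1ccc(OC)c(Br)c1B(O)O
F0 | step 9 | none | none
F2 | step 10 | 2,4,6-triisopropylbenzenesulfonyl hydrazone of cage ketone 18 (N–N bond syn to C7) | CC(C)=CC[C@@]12C3(OCCO3)CC[C@@H](O[Si](CC)(CC)CC)[C@@]14C/C(=N/NS(=O)(=O)c5c(C(C)C)cc(C(C)C)cc5C(C)C)C[C@@H]2c1c(OC)ccc(OC)c14
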